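**Plan**

1. Retrosynthesis: remove the sixteen benzyl ethers and a temporary C8–Br cap on the top unit; cut, as one event, the top interflavan bond C4–C8 and the O1–C2 bond of the top ring C; cut C3–C4 of the opened top unit (ring-A aldehyde plus ring-B alkyne) and the two lower C4–C8 bonds back to (−)-epicatechin.
2. Forward: benzylated (−)-epicatechin is grown to the all-4β→8 trimer by two Friedel–Crafts couplings; in parallel an open-chain (R,Z)-1,3-diarylallyl alcohol with a free ring-A phenol is made by asymmetric alkynylation and semi-hydrogenation.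
3. One flask then epoxidises the Z-alkene, closes ring C through O1–C2, ionises C4 and joins it to C8 of the trimer; hydrogenolysis removes benzyl groups and bromine.
4. Enabling feature: in the top unit C2 is benzylic to ring B and stands in a 1,6-relationship to the ring-A phenol oxygen O1, so an oxirane across C2–C3 is opened by O1 at C2 (6-endo); C4 is benzylic to the tri-oxygenated ring A, so its hydroxyl first directs the epoxidation and then leaves.
5. Stereochemistry: the eight centres of the lower units come from (−)-epicatechin (C2, C3) and from attack anti to C3–OH (C4); in the top unit one catalytic asymmetric alkynylation sets the carbinol, which relays to C3 (directed epoxidation) and C2 (inversion) and is finally replaced anti to C3–OH.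

Key step: step 12

Assumption: the BINOL/Ti(OiPr)4-catalysed alkynylzinc addition to aldehyde 4 is taken to follow the facial preference of simple aromatic aldehydes (Re-face attack with (R)-BINOL), which here corresponds to the (R)-carbinol; if the opposite sense is found, (S)-BINOL is used.

**Route**

Step 1
Reactants: 1 3,5-bis(benzyloxy)phenol
Product: 2 4,6-bis(benzyloxy)-2-hydroxybenzaldehyde
Conditions: MgCl2, Et3N, (CH2O)n, MeCN, reflux
Reagents that add atoms: paraformaldehyde (as formaldehyde), C=O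
Why: Magnesium-phenoxide-directed ortho-formylation (Casnati–Skattebøl) delivers formaldehyde only ortho to the hydroxyl, and the two ortho positions of 1 are equivalent, so a single salicylaldehyde should form.

Step 2
Reactants: 2 4,6-bis(benzyloxy)-2-hydroxybenzaldehyde
Product: 3 4,6-bis(benzyloxy)-3-bromo-2-hydroxybenzaldehyde
Conditions: NBS (1.0 equiv), CH2Cl2, −78 → 0 °C
Reagents that add atoms: N-bromosuccinimide, O=C1CCC(=O)N1Br
Why: Electrophilic aromatic bromination should go ortho to the chelated hydroxyl because the other free position is crowded between two benzyloxy groups, the same bias that sends NBS to C8 of 5,7-bis(benzyloxy)flavans; this bromine becomes the C8 cap of the top unit.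

Step 3
Reactants: 3 4,6-bis(benzyloxy)-3-bromo-2-hydroxybenzaldehyde
Product: 4 4,6-bis(benzyloxy)-3-bromo-2-[(tert-butyldimethylsilyl)oxy]benzaldehyde
Conditions: TBSCl, imidazole, DMF, rt → 40 °C
Reagents that add atoms: tert-butyldimethylsilyl chloride, CC(C)(C)[Si](C)(C)Cl
Why: Standard silylation of a phenol masks the acidic hydroxyl so that it cannot quench or misdirect the zinc and titanium species of step 5.

Step 4
Reactants: 5 3,4-bis(benzyloxy)benzaldehyde
Product: 6 1,2-bis(benzyloxy)-4-ethynylbenzene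
Conditions: dimethyl (1-diazo-2-oxopropyl)phosphonate, K2CO3, MeOH, rt
Reagents that add atoms: dimethyl (1-diazo-2-oxopropyl)phosphonate, COP(=O)(OC)C(=[N+]=[N-])C(C)=O
Why: Seyferth–Gilbert homologation in the Ohira–Bestmann variant converts an aromatic aldehyde into the terminal alkyne in one step under mild base that leaves benzyl ethers untouched.

Step 5
Reactants: 4 4,6-bis(benzyloxy)-3-bromo-2-[(tert-butyldimethylsilyl)oxy]benzaldehyde; 6 1,2-bis(benzyloxy)-4-ethynylbenzene
Product: 8 (R)-1-{4,6-bis(benzyloxy)-3-bromo-2-[(tert-butyldimethylsilyl)oxy]phenyl}-3-[3,4-bis(benzyloxy)phenyl]prop-2-yn-1-ol, via alkynylzinc reagent 7 (not isolated)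
Conditions: 6 (2 equiv), Et2Zn (2 equiv), toluene, reflux; then (R)-BINOL (20 mol %), Ti(OiPr)4 (50 mol %), 4, toluene/CH2Cl2, rt; aqueous work-up
Reagents that add atoms: none
Why: Catalytic enantioselective alkynylzinc addition to an aromatic aldehyde (BINOL/Ti(OiPr)4 system) forms the C3–C4 bond, and the chiral titanium complex should deliver the alkynyl group to the Re face to set the (R)-carbinol, the only centre of the top unit that a reagent has to create.

Step 6
Reactants: 8 (R)-1-{4,6-bis(benzyloxy)-3-bromo-2-[(tert-butyldimethylsilyl)oxy]phenyl}-3-[3,4-bis(benzyloxy)phenyl]prop-2-yn-1-ol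
Product: 9 (R)-1-[4,6-bis(benzyloxy)-3-bromo-2-hydroxyphenyl]-3-[3,4-bis(benzyloxy)phenyl]prop-2-yn-1-ol
Conditions: TBAF, AcOH, THF, 0 °C
Reagents that add atoms: none
Why: Fluoride cleavage of the aryl silyl ether, buffered with acetic acid, should free the phenol without ionising the propargylic alcohol or touching the carbinol centre.

Step 7
Reactants: 9 (R)-1-[4,6-bis(benzyloxy)-3-bromo-2-hydroxyphenyl]-3-[3,4-bis(benzyloxy)phenyl]prop-2-yn-1-ol
Product: 10 (1R,2Z)-1-[4,6-bis(benzyloxy)-3-bromo-2-hydroxyphenyl]-3-[3,4-bis(benzyloxy)phenyl]prop-2-en-1-ol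
Conditions: H2 (1 atm), Pd/CaCO3 poisoned with Pb(OAc)2 (Lindlar catalyst), quinoline, EtOAc, 0 °C → rt; product used directly
Reagents that add atoms: none
Why: Lindlar semi-hydrogenation adds hydrogen syn on the poisoned palladium surface and should stop at the Z-alkene, the geometry that later becomes the 2,3-cis relationship, while the carbinol centre, benzyl ethers and aryl bromide are left alone.

Step 8
Reactants: 11 (−)-epicatechin
Product: 12 5,7,3',4'-tetra-O-benzyl-(−)-epicatechin
Conditions: BnBr (4.4 equiv), K2CO3, DMF, 0 °C → rt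
Reagents that add atoms: benzyl bromide, BrCc1ccccc1
Why: Williamson etherification under carbonate base should alkylate the four phenols and not the far less acidic C3 alcohol, leaving C2 and C3 untouched.

Step 9
Reactants: 12 5,7,3',4'-tetra-O-benzyl-(−)-epicatechin
Product: 13 5,7,3',4'-tetra-O-benzyl-4β-(2-hydroxyethoxy)-(−)-epicatechin
Conditions: DDQ, ethylene glycol, CH2Cl2, rt
Reagents that add atoms: ethylene glycol, OCCO
Why: DDQ abstracts hydride from the benzylic C4 position activated by ring A and the glycol should add to the cation anti to the C3 hydroxyl (benzylic oxidation with alcohol capture), giving the established 4β-alkoxy C4 electrophile.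

Step 10
Reactants: 12 5,7,3',4'-tetra-O-benzyl-(−)-epicatechin (4 equiv); 13 5,7,3',4'-tetra-O-benzyl-4β-(2-hydroxyethoxy)-(−)-epicatechin
Product: 14 octa-O-benzyl epicatechin dimer (tetra-O-benzyl-epicatechin-(4β→8)-tetra-O-benzyl-epicatechin)
Conditions: montmorillonite K-10 clay (Al2Si4O10(OH)2·nH2O), CH2Cl2, 0 °C → rt
Reagents that add atoms: none
Why: Acid-clay-promoted Friedel–Crafts alkylation: the C4 cation from 13 should be attacked by C8 of 12 (the less hindered ring-A position) anti to the C3 hydroxyl, which sets the 4β→8 bond and the (R) centre at C4, while the excess of 12 suppresses over-alkylation and is recovered.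

Step 11
Reactants: 14 octa-O-benzyl epicatechin dimer (3 equiv); 13 5,7,3',4'-tetra-O-benzyl-4β-(2-hydroxyethoxy)-(−)-epicatechin
Product: 15 dodeca-O-benzyl epicatechin trimer (three tetra-O-benzyl-epicatechin units joined 4β→8)
Conditions: montmorillonite K-10 clay (Al2Si4O10(OH)2·nH2O), CH2Cl2, 0 °C → rt
Reagents that add atoms: none
Why: The same Friedel–Crafts chain extension: only the upper unit of 14 has a free C8, so the cation from 13 should add there, again anti to its own C3 hydroxyl, with the excess of 14 recovered.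

Step 12
Reactants: 10 (1R,2Z)-1-[4,6-bis(benzyloxy)-3-bromo-2-hydroxyphenyl]-3-[3,4-bis(benzyloxy)phenyl]prop-2-en-1-ol (1.2 equiv); 15 dodeca-O-benzyl epicatechin trimer (1.0 equiv)
Product: 18 C8-bromo hexadeca-O-benzyl epicatechin tetramer, via cis-epoxy alcohol 16 (not isolated), via flavan-3,4-diol 17 (not isolated)
Conditions: DMDO (1.1 equiv to 10), acetone/CH2Cl2, −40 → 0 °C, hold until 16 is consumed; evaporate at 0 °C; then 15, montmorillonite K-10 clay (Al2Si4O10(OH)2·nH2O), CH2Cl2, 0 °C → rt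
Reagents that add atoms: dimethyldioxirane, CC1(C)OO1
Why: DMDO should epoxidise the electron-rich Z-alkene of 10 on the face syn to the C4 hydroxyl in the conformer that 1,3-allylic strain enforces (H4 in the alkene plane), the hydrogen-bond-directed threo epoxidation of Z-allylic alcohols, which sets C3 and gives cis-epoxide 16 with ring A held over the face opposite to the oxirane oxygen. The ring-A phenol oxygen then opens the strained oxirane at the benzylic carbon C2 in a 6-endo-tet closure with inversion, the anti opening of aryl epoxides by phenols known from chroman and flavan-3-ol synthesis, so that the cis-epoxide gives the 2,3-cis ring C of 17 and C2 becomes (R). The clay then ionises the C4 hydroxyl of 17 to a cation stabilised by the three oxygens of ring A, and C8 of the upper unit of 15 adds anti to the C3 hydroxyl of this half-chair cation exactly as in steps 10 and 11, which sets C4 (S) and the 4β→8 bond; running epoxidation and coupling in one flask after evaporating the volatile oxidant follows the glycal-epoxide coupling tactic. The step needs 6-endo and not 5-exo opening, secured by the 3,4-bis(benzyloxy)phenyl group that makes C2 the electrophilic end of the oxirane; inversion and not a free C2 cation, secured by the preorganised internal nucleophile and by closing the ring before the acid clay is added; and a single arylation, secured by the bromine at C8 of the new unit and by the crowding of every C6 between two benzyloxy groups. The C4 hydroxyl is thus a traceless helper that directs the oxidant and then leaves as water.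

Step 13
Reactants: 18 C8-bromo hexadeca-O-benzyl epicatechin tetramer
Product: 19 epicatechin-(4β→8)-epicatechin-(4β→8)-epicatechin-(4β→8)-epicatechin (the target tetramer)
Conditions: H2 (1 atm), Pd(OH)2/C, NaHCO3 (1.0 equiv), THF/MeOH/H2O, rt
Reagents that add atoms: none
Why: Hydrogenolysis over Pd(OH)2/C should cleave all sixteen benzyl ethers and the C8–Br bond in one operation under near-neutral conditions that touch neither the interflavan bonds nor any stereocentre.

**Compound list**

1 | 3,5-bis(benzyloxy)phenol | Oc1cc(OCc2ccccc2)cc(OCc2ccccc2)c1 | starting material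
2 | 4,6-bis(benzyloxy)-2-hydroxybenzaldehyde | O=Cc1c(O)cc(OCc2ccccc2)cc1OCc1ccccc1 | intermediate
3 | 4,6-bis(benzyloxy)-3-bromo-2-hydroxybenzaldehyde | O=Cc1c(O)c(Br)c(OCc2ccccc2)cc1OCc1ccccc1 | intermediate
4 | 4,6-bis(benzyloxy)-3-bromo-2-[(tert-butyldimethylsilyl)oxy]benzaldehyde | O=Cc1c(O[Si](C)(C)C(C)(C)C)c(Br)c(OCc2ccccc2)cc1OCc1ccccc1 | intermediate
5 | 3,4-bis(benzyloxy)benzaldehyde | O=Cc1ccc(OCc2ccccc2)c(OCc2ccccc2)c1 | starting material
6 | 1,2-bis(benzyloxy)-4-ethynylbenzene | C#Cc1ccc(OCc2ccccc2)c(OCc2ccccc2)c1 | intermediate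
7 | {[3,4-bis(benzyloxy)phenyl]ethynyl}(ethyl)zinc | CC[Zn]C#Cc1ccc(OCc2ccccc2)c(OCc2ccccc2)c1 | intermediate
8 | (R)-1-{4,6-bis(benzyloxy)-3-bromo-2-[(tert-butyldimethylsilyl)oxy]phenyl}-3-[3,4-bis(benzyloxy)phenyl]prop-2-yn-1-ol | O[C@H](C#Cc1ccc(OCc2ccccc2)c(OCc2ccccc2)c1)c1c(O[Si](C)(C)C(C)(C)C)c(Br)c(OCc2ccccc2)cc1OCc1ccccc1 | intermediate
9 | (R)-1-[4,6-bis(benzyloxy)-3-bromo-2-hydroxyphenyl]-3-[3,4-bis(benzyloxy)phenyl]prop-2-yn-1-ol | O[C@H](C#Cc1ccc(OCc2ccccc2)c(OCc2ccccc2)c1)c1c(O)c(Br)c(OCc2ccccc2)cc1OCc1ccccc1 | intermediate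
10 | (1R,2Z)-1-[4,6-bis(benzyloxy)-3-bromo-2-hydroxyphenyl]-3-[3,4-bis(benzyloxy)phenyl]prop-2-en-1-ol | O[C@H](/C=C\c1ccc(OCc2ccccc2)c(OCc2ccccc2)c1)c1c(O)c(Br)c(OCc2ccccc2)cc1OCc1ccccc1 | intermediate
11 | (−)-epicatechin, (2R,3R) | Oc1cc(O)c2c(c1)O[C@H](c1ccc(O)c(O)c1)[C@H](O)C2 | starting material
12 | 5,7,3',4'-tetra-O-benzyl-(−)-epicatechin, (2R,3R), C3–OH free | c1c(OCc3ccccc3)cc(OCc3ccccc3)c2c1O[C@H](c1ccc(OCc3ccccc3)c(OCc3ccccc3)c1)[C@H](O)C2 | intermediate
13 | 5,7,3',4'-tetra-O-benzyl-4β-(2-hydroxyethoxy)-(−)-epicatechin (2,3-cis, 3,4-trans) | c1c(OCc3ccccc3)cc(OCc3ccccc3)c2c1O[C@H](c1ccc(OCc3ccccc3)c(OCc3ccccc3)c1)[C@H](O)[C@H]2OCCO | intermediate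
14 | octa-O-benzyl epicatechin dimer: tetra-O-benzyl-epicatechin-(4β→8)-tetra-O-benzyl-epicatechin, both C3–OH free | c1c(OCc3ccccc3)cc(OCc3ccccc3)c2c1O[C@H](c1ccc(OCc3ccccc3)c(OCc3ccccc3)c1)[C@H](O)[C@H]2c1c(OCc3ccccc3)cc(OCc3ccccc3)c2c1O[C@H](c1ccc(OCc3ccccc3)c(OCc3ccccc3)c1)[C@H](O)C2 | intermediate
15 | dodeca-O-benzyl epicatechin trimer: three tetra-O-benzyl-epicatechin units joined 4β→8, all C3–OH free, C8 of the upper unit free | c1c(OCc3ccccc3)cc(OCc3ccccc3)c2c1O[C@H](c1ccc(OCc3ccccc3)c(OCc3ccccc3)c1)[C@H](O)[C@H]2c1c(OCc3ccccc3)cc(OCc3ccccc3)c2c1O[C@H](c1ccc(OCc3ccccc3)c(OCc3ccccc3)c1)[C@H](O)[C@H]2c1c(OCc3ccccc3)cc(OCc3ccccc3)c2c1O[C@H](c1ccc(OCc3ccccc3)c(OCc3ccccc3)c1)[C@H](O)C2 | intermediate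
16 | (S)-[4,6-bis(benzyloxy)-3-bromo-2-hydroxyphenyl]{(2R,3S)-3-[3,4-bis(benzyloxy)phenyl]oxiran-2-yl}methanol (cis-oxirane, threo to the carbinol) | O[C@H]([C@H]1O[C@H]1c1ccc(OCc2ccccc2)c(OCc2ccccc2)c1)c1c(O)c(Br)c(OCc2ccccc2)cc1OCc1ccccc1 | intermediate
17 | (2R,3R,4S)-5,7-bis(benzyloxy)-2-[3,4-bis(benzyloxy)phenyl]-8-bromochromane-3,4-diol (2,3-cis, 3,4-trans) | Brc1c(OCc3ccccc3)cc(OCc3ccccc3)c2c1O[C@H](c1ccc(OCc3ccccc3)c(OCc3ccccc3)c1)[C@H](O)[C@H]2O | intermediate
18 | C8-bromo hexadeca-O-benzyl epicatechin tetramer: 8-bromo-tetra-O-benzyl-epicatechin-(4β→8)-[tetra-O-benzyl-epicatechin-(4β→8)]2-tetra-O-benzyl-epicatechin, all four C3–OH free | Brc1c(OCc3ccccc3)cc(OCc3ccccc3)c2c1O[C@H](c1ccc(OCc3ccccc3)c(OCc3ccccc3)c1)[C@H](O)[C@H]2c1c(OCc3ccccc3)cc(OCc3ccccc3)c2c1O[C@H](c1ccc(OCc3ccccc3)c(OCc3ccccc3)c1)[C@H](O)[C@H]2c1c(OCc3ccccc3)cc(OCc3ccccc3)c2c1O[C@H](c1ccc(OCc3ccccc3)c(OCc3ccccc3)c1)[C@H](O)[C@H]2c1c(OCc3ccccc3)cc(OCc3ccccc3)c2c1O[C@H](c1ccc(OCc3ccccc3)c(OCc3ccccc3)c1)[C@H](O)C2 | intermediate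
19 | epicatechin-(4β→8)-epicatechin-(4β→8)-epicatechin-(4β→8)-epicatechin, the target procyanidin tetramer | Oc1cc(O)c2c(c1)O[C@H](c1ccc(O)c(O)c1)[C@H](O)[C@H]2c1c(O)cc(O)c2c1O[C@H](c1ccc(O)c(O)c1)[C@H](O)[C@H]2c1c(O)cc(O)c2c1O[C@H](c1ccc(O)c(O)c1)[C@H](O)[C@H]2c1c(O)cc(O)c2c1O[C@H](c1ccc(O)c(O)c1)[C@H](O)C2 | target

**Step count and risks**

Total step count: 13. Longest linear sequence: 8 steps (steps 1, 2, 3, 5, 6, 7, 12, 13).

Steps most likely to fail:

Step 12. The oxirane may open through a free benzylic cation at C2, which would erode the 2,3-cis relationship. It may also rearrange by hydride shift to a ketone, or the phenol may be oxidised by the dioxirane before the alkene reacts. The fallback sets out from 12 and comes back to the route at 18; ring C of the top unit is then taken from the natural monomer and not closed. NBS (CH2Cl2, −78 °C) should brominate 12 at C8 to give 8-bromo-5,7,3',4'-tetra-O-benzyl-(−)-epicatechin F1. DDQ and ethylene glycol in CH2Cl2 then oxidise C4 to give 8-bromo-5,7,3',4'-tetra-O-benzyl-4β-(2-hydroxyethoxy)-(−)-epicatechin F2. F2 and trimer 15 are coupled with the K-10 clay as in step 11 to give 18.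

Step 5. Addition to the electron-rich, doubly ortho-substituted aldehyde may be slow, and discrimination between its two faces may be poor. The fallback sets out from 4 and 6 and comes back at 8. The lithium acetylide of 6 (n-BuLi, THF, −78 °C) is added to 4 and quenched cold to give racemic 1-{4,6-bis(benzyloxy)-3-bromo-2-[(tert-butyldimethylsilyl)oxy]phenyl}-3-[3,4-bis(benzyloxy)phenyl]prop-2-yn-1-ol F3. MnO2 in CH2Cl2 oxidises it to 1-{4,6-bis(benzyloxy)-3-bromo-2-[(tert-butyldimethylsilyl)oxy]phenyl}-3-[3,4-bis(benzyloxy)phenyl]prop-2-yn-1-one F4. Corey–Bakshi–Shibata reduction ((S)-2-methyl-CBS-oxazaborolidine, catecholborane, toluene, −78 °C), with the twisted aryl group as the large and the alkynyl group as the small substituent, should then give 8.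

Step 7. The hydrogenation may run on to the saturated chain, the Z-alkene may isomerise to E on the catalyst, the C–Br or the doubly benzylic C–O bond may be hydrogenolysed, and the product may ionise and close to a flav-3-ene. The fallback sets out from 8 and comes back at 10. Alkyne 8 is treated with Ti(OiPr)4 and iPrMgCl (Et2O, −78 → −40 °C), which form an alkyne complex of divalent titanium. Hydrolysis with water delivers both hydrogens syn and should give (1R,2Z)-1-{4,6-bis(benzyloxy)-3-bromo-2-[(tert-butyldimethylsilyl)oxy]phenyl}-3-[3,4-bis(benzyloxy)phenyl]prop-2-en-1-ol F5. Desilylation with TBAF and AcOH as in step 6 then gives 10.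

**Further compounds**

F1 | step 12 | 8-bromo-5,7,3',4'-tetra-O-benzyl-(−)-epicatechin | Brc1c(OCc3ccccc3)cc(OCc3ccccc3)c2c1O[C@H](c1ccc(OCc3ccccc3)c(OCc3ccccc3)c1)[C@H](O)C2
F2 | step 12 | 8-bromo-5,7,3',4'-tetra-O-benzyl-4β-(2-hydroxyethoxy)-(−)-epicatechin | Brc1c(OCc3ccccc3)cc(OCc3ccccc3)c2c1O[C@H](c1ccc(OCc3ccccc3)c(OCc3ccccc3)c1)[C@H](O)[C@H]2OCCO
F3 | step 5 | racemic 1-{4,6-bis(benzyloxy)-3-bromo-2-[(tert-butyldimethylsilyl)oxy]phenyl}-3-[3,4-bis(benzyloxy)phenyl]prop-2-yn-1-ol | OC(C#Cc1ccc(OCc2ccccc2)c(OCc2ccccc2)c1)c1c(O[Si](C)(C)C(C)(C)C)c(Br)c(OCc2ccccc2)cc1OCc1ccccc1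
F4 | step 5 | 1-{4,6-bis(benzyloxy)-3-bromo-2-[(tert-butyldimethylsilyl)oxy]phenyl}-3-[3,4-bis(benzyloxy)phenyl]prop-2-yn-1-one | O=C(C#Cc1ccc(OCc2ccccc2)c(OCc2ccccc2)c1)c1c(O[Si](C)(C)C(C)(C)C)c(Br)c(OCc2ccccc2)cc1OCc1ccccc1
F5 | step 7 | (1R,2Z)-1-{4,6-bis(benzyloxy)-3-bromo-2-[(tert-butyldimethylsilyl)oxy]phenyl}-3-[3,4-bis(benzyloxy)phenyl]prop-2-en-1-ol | O[C@H](/C=C\c1ccc(OCc2ccccc2)c(OCc2ccccc2)c1)c1c(O[Si](C)(C)C(C)(C)C)c(Br)c(OCc2ccccc2)cc1OCc1ccccc1
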